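Open a ledger on the substrate, the limiting reagent: the reagent stands at 4.00 equiv, and blue's substrate has fallen to 0 % by 25.0 s. The flasks differ in the charged [substrate], and the catalyst loading stays at 10 mol%.

in all of them: catalyst 10 mol%
- grey: substrate 2.4 mM; reagent 4 equiv; run made earlier
- blue: substrate 270 mM; reagent 4 equiv; run made earlier
- gamma: substrate 2.0 mM; reagent 4.00 equiv; time 2.0 min
- beta: substrate 6.0 mM; reagent 4.00 equiv; time 2.0 min
- delta: substrate 20 mM; reagent 4.00 equiv; time 2.0 min
- eta: substrate 60 mM; reagent 4.00 equiv; time 2.0 min
- zeta: substrate 200 mM; reagent 4.00 equiv; time 2.0 min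

- grey (time / s: target / %, substrate / %): 10.0: 0, 94; 12.0: 0, 95; 25.0: 3, 91; 40.0: 5, 88; 50.0: 5, 82; 60.0: 10, 81; 80.0: 7, 77
- blue (time / s: target / %, substrate / %): 10.0: 22, 16; 15.0: 48, 3; 25.0: 49, 0; 40.0: 51, 1; 60.0: 51, 1; 80.0: 49, 2

(standard deviation of a reading: 1.5 percentage points)

- "hardly changes" means that all values lie within two and a half points (for a concentration: within two and a half percent of the largest)

- amount of target at the end, in percent of the substrate charged for gamma, beta, delta, eta, zeta, in this order
- the course of these numbers from the first flask to the last (falls all the way / rises, then falls / falls, then rises / hardly changes / rises all the way)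

Each reading splits the charge into three entries: target, substrate left, and a remainder that is missing. Grey at 80.0 s shows 7 % target, 77 % substrate and 16.0 % missing. Blue at 60.0 s shows 51 % target, 1 % substrate and 48.0 % missing. Blue's missing entry shrinks from 62.0 % at 10.0 s to 49.0 % at 15.0 s, beside a catalyst loading of 10 mol%. Part of it therefore seems to come back, and we read the split late.

We define the split ratio ρ, a selectivity factor, as target gained per unit of substrate gone missing. Summed over its last three readings to tame the scatter, grey gives ρ = 0.579. Blue's last three give 1.04, which is larger than grey's.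

The books then close with one line: target equals the substrate consumed times ρ/(1+ρ). For consumption we use a clock. Grey's readings give a decay constant of 0.00327 s⁻¹, and we assume that it scales with the charge. We then reckon that gamma consumes 27.9 %, and grey's ρ gives 10.2 % target. For zeta we take the substrate as consumed, since the time is longer than blue's 25.0 s even when that is scaled by the two charges, and blue's ρ gives 51.0 %. By the same clock we reckon that delta consumes 96.2 %. With blue's ρ, our estimate for delta is 49.1 %, so our row rises and levels.

The forecast, lower at delta than our estimate, gives 10 %, 25 %, 45 %, 50 %, 50 %, rises all the way, in its words “The yield climbs, then levels off”.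

The flasks give 9.98 %, 35.4 %, 72.2 %, 64.6 %, 52.4 %: rises, then falls.

    substrate + reagent + catalyst → target + catalyst, rate k1*[substrate]*[reagent]*[catalyst]/(1 + ([substrate]/sat1)) (3.00 mM, k = 1200 M⁻² s⁻¹)
    substrate + catalyst ⇌ idle complex, settled at all times (K = 140 M⁻¹)
    2 substrate → homo dimer (k = 0.380 M⁻¹ s⁻¹)

Read as rates, ρ compares the target step with the homo dimer step, and in gamma that ratio drifts up from 0.61 just after the start to 0.75 at 0.964 min. Counted in substrate, at 2.00 min gamma holds 9.98 % target against 13.5 % homo dimer, a ratio of 0.739 beside grey's reading of 0.579, zeta holds 52.4 % against 47.6 %, a ratio of 1.10 beside blue's reading of 1.04, and delta holds 72.2 % against 27.8 %, a ratio of 2.60.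

(The numbers in the tables stem from a simulated flask from invented constants; the scatter is artificial.)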